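The route rests on cutting the farnesyl chain (C1' = ether CH2) at C5'–C6' and at the C7' methyl. The key step exploits the E-trisubstituted C6'=C7' alkene, methylated at C7' and flanked by the oxygen-bearing carbons C5' and C8': zirconium-catalysed syn methylalumination of an (R)-C8'-silyloxy terminal alkyne builds that alkene, and the alkenylalane then attacks a C5' aldehyde already carrying the coumarin ether (no ring forms; the coumarin bicycle is a spectator). C8' is set beforehand by asymmetric transfer hydrogenation; C5' forms as both epimers and is set S by oxidation and oxazaborolidine reduction, followed by acetylation and desilylation.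

Key step: step 10

Remarks
- Structure check: CIP analysis of the target gives 5'S (O > C6' > C4' > H), 8'R (O > C7' > C9' > H) and E geometry for both C2'=C3' and C6'=C7'. The acetate is on C5' and the free hydroxyl on C8'. No structure needed correcting.
- Assumption: tert-butyl(but-3-yn-1-yloxy)dimethylsilane (11) is bought; otherwise it is one silylation (TBSCl, imidazole) from but-3-yn-1-ol.
- The key step is run without a chiral additive, because the remote C8' centre cannot bias C5'. Its product 21 is therefore the pair of C5' epimers, and the single (5'S,8'R) alcohol is compound 23.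

Step 1
Reactants: 1 4-methylpent-3-enoic acid
Product: 3 N-methoxy-N,4-dimethylpent-3-enamide, via acylimidazole 2 (not isolated)
Conditions: CDI, CH2Cl2, rt; then MeNH(OMe)·HCl, rt
Reagents that add atoms: N,O-dimethylhydroxylamine hydrochloride, CNOC.Cl; 1,1'-carbonyldiimidazole, O=C(n1ccnc1)n1ccnc1 (imidazolyl group of intermediate 2 only)
Why: Amide coupling through the acylimidazole 2 runs without strong acid or base, so the β,γ-alkene of the acid stays out of conjugation.

Step 2
Reactants: 3 N-methoxy-N,4-dimethylpent-3-enamide; 4 ethynyltrimethylsilane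
Product: 7 6-methyl-1-(trimethylsilyl)hept-5-en-1-yn-3-one, via lithium (trimethylsilyl)acetylide 5 (not isolated), via tetrahedral lithium alkoxide 6 (not isolated)
Conditions: 4, n-BuLi, THF, −78 °C; then 3, −78 to −20 °C; cold aq. NH4Cl
Reagents that add atoms: n-butyllithium, [Li]CCCC (lithium of intermediates 5 and 6 only)
Why: Weinreb ketone synthesis: the lithium acetylide adds once because the chelated tetrahedral adduct 6 survives until the cold quench, which releases the skipped ynone without over-addition.

Step 3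
Reactants: 7 6-methyl-1-(trimethylsilyl)hept-5-en-1-yn-3-one
Product: 8 (R)-6-methyl-1-(trimethylsilyl)hept-5-en-1-yn-3-ol
Conditions: Ru[(R,R)-TsDPEN](p-cymene) (2 mol%, preformed from [RuCl2(p-cymene)]2, (R,R)-N-tosyl-1,2-diphenylethylenediamine and KOH), i-PrOH, rt
Reagents that add atoms: none
Why: Noyori asymmetric transfer hydrogenation of an alkynyl ketone, in which the (R,R)-TsDPEN ruthenium hydride places the alkynyl group where the aryl group of an aryl alkyl ketone sits and so delivers hydride to the face that gives the R carbinol (the later C8'), leaving the alkene and the C–Si bond alone.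

Step 4
Reactants: 8 (R)-6-methyl-1-(trimethylsilyl)hept-5-en-1-yn-3-ol
Product: 9 (R)-3-(tert-butyldimethylsilyloxy)-6-methyl-1-(trimethylsilyl)hept-5-en-1-yne
Conditions: TBSCl, imidazole, DMF, rt
Reagents that add atoms: tert-butyldimethylsilyl chloride, CC(C)(C)[Si](C)(C)Cl
Why: Standard imidazole-promoted silylation of a secondary alcohol; the bulky TBS group is chosen to survive Me3Al and to shield the propargylic oxygen in step 10, and the stereocentre is not touched.

Step 5
Reactants: 9 (R)-3-(tert-butyldimethylsilyloxy)-6-methyl-1-(trimethylsilyl)hept-5-en-1-yne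
Product: 10 (R)-3-(tert-butyldimethylsilyloxy)-6-methylhept-5-en-1-yne
Conditions: K2CO3 (0.2 equiv), MeOH, rt
Reagents that add atoms: none
Why: Methanolysis of the alkynyl C–Si bond by catalytic methoxide (protodesilylation) is selective because the O-TBS ether is far less labile to K2CO3 in MeOH, and doing it after O-silylation avoids a volatile free alkynol.

Step 6
Reactants: 11 tert-butyl(but-3-yn-1-yloxy)dimethylsilane; 12 trimethylaluminium
Product: 15 (E)-5-(tert-butyldimethylsilyloxy)-3-methylpent-2-en-1-ol, via alkenyldimethylalane 13 (not isolated), via lithium alkenylaluminate 14 (not isolated)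
Conditions: Me3Al (2.5 equiv), Cp2ZrCl2 (0.25 equiv), CH2Cl2, 0 °C to rt; evaporate; n-BuLi, THF–hexane, −78 to 0 °C; (CH2O)n, rt; aq. potassium sodium tartrate
Reagents that add atoms: paraformaldehyde (as formaldehyde), C=O; trimethylaluminium (compound 12), C[Al](C)C; n-butyllithium, [Li]CCCC (butyl and lithium of intermediate 14 only)
Why: Negishi zirconium-catalysed methylalumination adds CH3 and Al syn with methyl on the internal carbon, and the derived butyl aluminate 14 is nucleophilic enough to take up formaldehyde with retention, which fixes the E C2'=C3' alkene and installs C1'.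

Step 7
Reactants: 15 (E)-5-(tert-butyldimethylsilyloxy)-3-methylpent-2-en-1-ol; 16 umbelliferone
Product: 17 7-{[(E)-5-(tert-butyldimethylsilyloxy)-3-methylpent-2-en-1-yl]oxy}-2H-chromen-2-one
Conditions: PPh3, DIAD, THF, 0 °C to rt
Reagents that add atoms: none
Why: Mitsunobu etherification of an acidic phenol with an unhindered primary allylic alcohol proceeds by SN2 displacement at C1' under neutral conditions that leave the lactone and the silyl ether intact.

Step 8
Reactants: 17 7-{[(E)-5-(tert-butyldimethylsilyloxy)-3-methylpent-2-en-1-yl]oxy}-2H-chromen-2-one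
Product: 18 7-{[(E)-5-hydroxy-3-methylpent-2-en-1-yl]oxy}-2H-chromen-2-one
Conditions: HF·pyridine, pyridine, THF, 0 °C to rt
Reagents that add atoms: none
Why: Fluoride-mediated desilylation of a primary TBS ether with pyridine-buffered HF·pyridine avoids both the hydroxide that would open the lactone and the strong acid that would ionise the aryl allyl ether.

Step 9
Reactants: 18 7-{[(E)-5-hydroxy-3-methylpent-2-en-1-yl]oxy}-2H-chromen-2-one
Product: 19 (E)-3-methyl-5-[(2-oxo-2H-chromen-7-yl)oxy]pent-3-enal
Conditions: Dess–Martin periodinane, pyridine, CH2Cl2, 0 °C; crude aldehyde dried azeotropically (toluene) and used at once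
Reagents that add atoms: none
Why: Dess–Martin oxidation of the homoallylic primary alcohol runs at 0 °C under buffered, non-basic conditions, so the β,γ-unsaturated aldehyde can be taken on crude before the C2'=C3' alkene has a chance to move into conjugation.

Step 10
Reactants: 10 (R)-3-(tert-butyldimethylsilyloxy)-6-methylhept-5-en-1-yne; 12 trimethylaluminium; 19 (E)-3-methyl-5-[(2-oxo-2H-chromen-7-yl)oxy]pent-3-enal
Product: 21 7-{[(2E,6E,8R)-8-(tert-butyldimethylsilyloxy)-5-hydroxy-3,7,11-trimethyldodeca-2,6,10-trien-1-yl]oxy}-2H-chromen-2-one as the pair of C5' epimers, via alkenyldimethylalane 20 (not isolated)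
Conditions: 10, Me3Al (2.5 equiv), Cp2ZrCl2 (0.25 equiv), CH2Cl2, 0 °C to rt; volatiles and surplus Me3Al removed in vacuo; CH2Cl2, 19 (0.8 equiv), −78 to −20 °C; aq. potassium sodium tartrate
Reagents that add atoms: trimethylaluminium (compound 12), C[Al](C)C
Why: Cp2ZrCl2 and Me3Al form a methylzirconocene–aluminate pair that adds CH3–metal syn across the terminal alkyne, methyl to the internal carbon C7' and metal to C6', and transmetalation leaves the (E)-alkenyldimethylalane 20, so the C7'–CH3 bond and the E geometry of C6'=C7' are fixed together. Once the surplus Me3Al has been pumped off, the aldehyde coordinates to aluminium and the sp2 carbon C6' migrates to the carbonyl carbon C5' with retention of alkene geometry, faster than a methyl group would. The closest known reaction type is the Negishi zirconium-catalysed methylalumination of a terminal alkyne followed by direct addition of the alkenylalane to an aldehyde; no ring is closed. The new stereocentre C5' has no controlling element, because C8' lies across the alkene and the OTBS group cannot chelate, so both C5' epimers are expected and steps 11 and 12 converge them. The step needs regioselective syn carbometalation, secured by the terminal alkyne and the bulky non-coordinating silyl ether, and chemoselective attack on the aldehyde over the coumarin lactone and the aryl allyl ether, secured by the higher electrophilicity of the aldehyde and by keeping the addition at or below −20 °C.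

Step 11
Reactants: 21 7-{[(2E,6E,8R)-8-(tert-butyldimethylsilyloxy)-5-hydroxy-3,7,11-trimethyldodeca-2,6,10-trien-1-yl]oxy}-2H-chromen-2-one (both C5' epimers)
Product: 22 7-{[(2E,6E,8R)-8-(tert-butyldimethylsilyloxy)-3,7,11-trimethyl-5-oxododeca-2,6,10-trien-1-yl]oxy}-2H-chromen-2-one
Conditions: Dess–Martin periodinane, pyridine, CH2Cl2, 0 °C
Reagents that add atoms: none
Why: Dess–Martin oxidation of the secondary allylic alcohol turns both C5' epimers into one enone, again under buffered conditions that leave the C4' methylene between ketone and alkene, the C8' centre and the silyl ether alone.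

Step 12
Reactants: 22 7-{[(2E,6E,8R)-8-(tert-butyldimethylsilyloxy)-3,7,11-trimethyl-5-oxododeca-2,6,10-trien-1-yl]oxy}-2H-chromen-2-one
Product: 23 7-{[(2E,5S,6E,8R)-8-(tert-butyldimethylsilyloxy)-5-hydroxy-3,7,11-trimethyldodeca-2,6,10-trien-1-yl]oxy}-2H-chromen-2-one
Conditions: (R)-tetrahydro-1-methyl-3,3-diphenyl-1H,3H-pyrrolo[1,2-c][1,3,2]oxazaborole ((R)-Me-CBS, 0.3 equiv), catecholborane, toluene, −78 °C; MeOH, aq. NaHCO3
Reagents that add atoms: none
Why: Corey–Bakshi–Shibata reduction: the (R)-oxazaborolidine binds the ketone with the alkenyl C6' arm as the large group and delivers hydride from catecholborane to the face that gives 5'S (the sense in which the (R)-catalyst gives S carbinols from aryl or alkenyl alkyl ketones), while catecholborane at −78 °C does not hydroborate the trisubstituted alkenes or reduce the lactone.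

Step 13
Reactants: 23 7-{[(2E,5S,6E,8R)-8-(tert-butyldimethylsilyloxy)-5-hydroxy-3,7,11-trimethyldodeca-2,6,10-trien-1-yl]oxy}-2H-chromen-2-one
Product: 24 (2E,5S,6E,8R)-8-(tert-butyldimethylsilyloxy)-3,7,11-trimethyl-1-[(2-oxo-2H-chromen-7-yl)oxy]dodeca-2,6,10-trien-5-yl acetate
Conditions: Ac2O, pyridine, DMAP (cat.), CH2Cl2, 0 °C to rt
Reagents that add atoms: acetic anhydride, CC(=O)OC(C)=O
Why: DMAP-catalysed acylation of the only free hydroxyl (C5') with retention of configuration; C8' is still silylated so no regiochemical question arises.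

Step 14
Reactants: 24 (2E,5S,6E,8R)-8-(tert-butyldimethylsilyloxy)-3,7,11-trimethyl-1-[(2-oxo-2H-chromen-7-yl)oxy]dodeca-2,6,10-trien-5-yl acetate
Product: 25 (2E,5S,6E,8R)-8-hydroxy-3,7,11-trimethyl-1-[(2-oxo-2H-chromen-7-yl)oxy]dodeca-2,6,10-trien-5-yl acetate (target)
Conditions: HF·pyridine, pyridine, THF, 0 °C to rt
Reagents that add atoms: none
Why: Fluoride-mediated cleavage of the secondary allylic TBS ether with buffered HF·pyridine spares the acetate, the lactone and the aryl allyl ether, and the acetate cannot migrate because the E C6'=C7' alkene holds C5' and C8' apart.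

Compound list
1 | 4-methylpent-3-enoic acid | CC(C)=CCC(=O)O | starting material
2 | 1-(4-methylpent-3-enoyl)-1H-imidazole | CC(C)=CCC(=O)n1ccnc1 | intermediate (not isolated)
3 | N-methoxy-N,4-dimethylpent-3-enamide | CC(C)=CCC(=O)N(C)OC | intermediate
4 | ethynyltrimethylsilane | C#C[Si](C)(C)C | starting material
5 | lithium (trimethylsilyl)acetylide | [Li]C#C[Si](C)(C)C | intermediate (not isolated)
6 | lithium 3-[methoxy(methyl)amino]-6-methyl-1-(trimethylsilyl)hept-5-en-1-yn-3-olate | CC(C)=CCC(O[Li])(C#C[Si](C)(C)C)N(C)OC | intermediate (not isolated)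
7 | 6-methyl-1-(trimethylsilyl)hept-5-en-1-yn-3-one | CC(C)=CCC(=O)C#C[Si](C)(C)C | intermediate
8 | (R)-6-methyl-1-(trimethylsilyl)hept-5-en-1-yn-3-ol | C[Si](C)(C)C#C[C@H](O)CC=C(C)C | intermediate
9 | (R)-3-(tert-butyldimethylsilyloxy)-6-methyl-1-(trimethylsilyl)hept-5-en-1-yne | C[Si](C)(C)C#C[C@H](O[Si](C)(C)C(C)(C)C)CC=C(C)C | intermediate
10 | (R)-3-(tert-butyldimethylsilyloxy)-6-methylhept-5-en-1-yne | C#C[C@H](O[Si](C)(C)C(C)(C)C)CC=C(C)C | intermediate
11 | tert-butyl(but-3-yn-1-yloxy)dimethylsilane | C#CCCO[Si](C)(C)C(C)(C)C | starting material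
12 | trimethylaluminium | C[Al](C)C | starting material
13 | (E)-[4-(tert-butyldimethylsilyloxy)-2-methylbut-1-en-1-yl]dimethylalane | C[Al](C)/C=C(\C)CCO[Si](C)(C)C(C)(C)C | intermediate (not isolated)
14 | lithium butyl[(E)-4-(tert-butyldimethylsilyloxy)-2-methylbut-1-en-1-yl]dimethylaluminate | [Li+].CCCC[Al-](C)(C)/C=C(\C)CCO[Si](C)(C)C(C)(C)C | intermediate (not isolated)
15 | (E)-5-(tert-butyldimethylsilyloxy)-3-methylpent-2-en-1-ol | OC/C=C(\C)CCO[Si](C)(C)C(C)(C)C | intermediate
16 | umbelliferone (7-hydroxy-2H-chromen-2-one) | O=c1ccc2ccc(O)cc2o1 | starting material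
17 | 7-{[(E)-5-(tert-butyldimethylsilyloxy)-3-methylpent-2-en-1-yl]oxy}-2H-chromen-2-one | CC(C)(C)[Si](C)(C)OCC/C(C)=C/COc1ccc2ccc(=O)oc2c1 | intermediate
18 | 7-{[(E)-5-hydroxy-3-methylpent-2-en-1-yl]oxy}-2H-chromen-2-one | OCC/C(C)=C/COc1ccc2ccc(=O)oc2c1 | intermediate
19 | (E)-3-methyl-5-[(2-oxo-2H-chromen-7-yl)oxy]pent-3-enal | O=CC/C(C)=C/COc1ccc2ccc(=O)oc2c1 | intermediate
20 | [(1E,3R)-3-(tert-butyldimethylsilyloxy)-2,6-dimethylhepta-1,5-dien-1-yl]dimethylalane | C[Al](C)/C=C(\C)[C@H](O[Si](C)(C)C(C)(C)C)CC=C(C)C | intermediate (not isolated)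
21 | 7-{[(2E,6E,8R)-8-(tert-butyldimethylsilyloxy)-5-hydroxy-3,7,11-trimethyldodeca-2,6,10-trien-1-yl]oxy}-2H-chromen-2-one, pair of C5' epimers | OC(/C=C(\C)[C@H](O[Si](C)(C)C(C)(C)C)CC=C(C)C)C/C(C)=C/COc1ccc2ccc(=O)oc2c1 | intermediate
22 | 7-{[(2E,6E,8R)-8-(tert-butyldimethylsilyloxy)-3,7,11-trimethyl-5-oxododeca-2,6,10-trien-1-yl]oxy}-2H-chromen-2-one | O=C(/C=C(\C)[C@H](O[Si](C)(C)C(C)(C)C)CC=C(C)C)C/C(C)=C/COc1ccc2ccc(=O)oc2c1 | intermediate
23 | 7-{[(2E,5S,6E,8R)-8-(tert-butyldimethylsilyloxy)-5-hydroxy-3,7,11-trimethyldodeca-2,6,10-trien-1-yl]oxy}-2H-chromen-2-one | O[C@H](/C=C(\C)[C@H](O[Si](C)(C)C(C)(C)C)CC=C(C)C)C/C(C)=C/COc1ccc2ccc(=O)oc2c1 | intermediate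
24 | (2E,5S,6E,8R)-8-(tert-butyldimethylsilyloxy)-3,7,11-trimethyl-1-[(2-oxo-2H-chromen-7-yl)oxy]dodeca-2,6,10-trien-5-yl acetate | CC(=O)O[C@H](/C=C(\C)[C@H](O[Si](C)(C)C(C)(C)C)CC=C(C)C)C/C(C)=C/COc1ccc2ccc(=O)oc2c1 | intermediate
25 | (2E,5S,6E,8R)-8-hydroxy-3,7,11-trimethyl-1-[(2-oxo-2H-chromen-7-yl)oxy]dodeca-2,6,10-trien-5-yl acetate | CC(=O)O[C@H](/C=C(\C)[C@H](O)CC=C(C)C)C/C(C)=C/COc1ccc2ccc(=O)oc2c1 | target

Total step count: 14. Longest linear sequence: 10 steps (steps 1–5, then 10–14); the aldehyde branch (steps 6–9) has 4 steps.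

Steps most likely to fail

Step 10. The alane may enolise the β,γ-unsaturated aldehyde or make it self-condense. It may also transfer methyl in place of the alkenyl group, or the aluminium Lewis acids may ionise the aryl allyl ether, so that conversion to the adduct stalls. The fallback separates metalation from carbonyl addition. Alane 20, made from 10 as in step 10, would be quenched with iodine (THF, −30 °C) to give (R,E)-tert-butyl[(1-iodo-2,6-dimethylhepta-1,5-dien-3-yl)oxy]dimethylsilane F1. F1 would then be joined to aldehyde 19 by a Nozaki–Hiyama–Kishi coupling (CrCl2, NiCl2 cat., DMSO, rt), which is neutral and tolerates enolisable aldehydes and lactones. The fallback sets out from 10 and comes back to the route at 21.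

Step 9. The C2'=C3' alkene may migrate into conjugation with the new aldehyde, or the aldehyde may enolise and condense during oxidation and handling. The fallback releases the aldehyde by glycol cleavage, which needs neither base nor acid.
- Pent-4-yne-1,2-diol F2 (bought, or from glycidol and lithium acetylide) would be bis-silylated (TBSCl, imidazole, DMF) to 4,5-bis(tert-butyldimethylsilyloxy)pent-1-yne F3.
- Methylalumination with 12 and hydroxymethylation as in step 6 would pass through [(E)-4,5-bis(tert-butyldimethylsilyloxy)-2-methylpent-1-en-1-yl]dimethylalane F4 and lithium butyl[(E)-4,5-bis(tert-butyldimethylsilyloxy)-2-methylpent-1-en-1-yl]dimethylaluminate F5 to (E)-5,6-bis(tert-butyldimethylsilyloxy)-3-methylhex-2-en-1-ol F6.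
- Mitsunobu etherification with umbelliferone 16 as in step 7 would give 7-{[(E)-5,6-bis(tert-butyldimethylsilyloxy)-3-methylhex-2-en-1-yl]oxy}-2H-chromen-2-one F7.
- HF·pyridine would free 7-{[(E)-5,6-dihydroxy-3-methylhex-2-en-1-yl]oxy}-2H-chromen-2-one F8.
- NaIO4 (THF, pH 7 buffer, 0 °C) would cleave the glycol to aldehyde 19.

The fallback sets out from 16 and 12 and comes back to the route at 19.

Step 12. Facial discrimination may be poor, because the alkenyl arm and the allyl-type CH2 arm of enone 22 differ little in size. The fallback drops the oxidation–reduction pair. The C5' epimers of 21 would be separated by chromatography and assigned by Mosher ester analysis. The 5'S epimer is compound 23 and goes straight to step 13. The 5'R epimer, 7-{[(2E,5R,6E,8R)-8-(tert-butyldimethylsilyloxy)-5-hydroxy-3,7,11-trimethyldodeca-2,6,10-trien-1-yl]oxy}-2H-chromen-2-one F9, would be converted into acetate 24 by Mitsunobu inversion with acetic acid (PPh3, DIAD, AcOH, toluene, 0 °C). The fallback sets out from 21 and comes back to the route at 23 and at 24.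

Further compounds
F1 | step 10 | (R,E)-tert-butyl[(1-iodo-2,6-dimethylhepta-1,5-dien-3-yl)oxy]dimethylsilane | I/C=C(\C)[C@H](O[Si](C)(C)C(C)(C)C)CC=C(C)C
F2 | step 9 | pent-4-yne-1,2-diol | C#CCC(O)CO
F3 | step 9 | 4,5-bis(tert-butyldimethylsilyloxy)pent-1-yne | C#CCC(CO[Si](C)(C)C(C)(C)C)O[Si](C)(C)C(C)(C)C
F4 | step 9 | [(E)-4,5-bis(tert-butyldimethylsilyloxy)-2-methylpent-1-en-1-yl]dimethylalane | C[Al](C)/C=C(\C)CC(CO[Si](C)(C)C(C)(C)C)O[Si](C)(C)C(C)(C)C
F5 | step 9 | lithium butyl[(E)-4,5-bis(tert-butyldimethylsilyloxy)-2-methylpent-1-en-1-yl]dimethylaluminate | [Li+].CCCC[Al-](C)(C)/C=C(\C)CC(CO[Si](C)(C)C(C)(C)C)O[Si](C)(C)C(C)(C)C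
F6 | step 9 | (E)-5,6-bis(tert-butyldimethylsilyloxy)-3-methylhex-2-en-1-ol | OC/C=C(\C)CC(CO[Si](C)(C)C(C)(C)C)O[Si](C)(C)C(C)(C)C
F7 | step 9 | 7-{[(E)-5,6-bis(tert-butyldimethylsilyloxy)-3-methylhex-2-en-1-yl]oxy}-2H-chromen-2-one | CC(C)(C)[Si](C)(C)OCC(C/C(C)=C/COc1ccc2ccc(=O)oc2c1)O[Si](C)(C)C(C)(C)C
F8 | step 9 | 7-{[(E)-5,6-dihydroxy-3-methylhex-2-en-1-yl]oxy}-2H-chromen-2-one | OCC(O)C/C(C)=C/COc1ccc2ccc(=O)oc2c1
F9 | step 12 | 7-{[(2E,5R,6E,8R)-8-(tert-butyldimethylsilyloxy)-5-hydroxy-3,7,11-trimethyldodeca-2,6,10-trien-1-yl]oxy}-2H-chromen-2-one | O[C@@H](/C=C(\C)[C@H](O[Si](C)(C)C(C)(C)C)CC=C(C)C)C/C(C)=C/COc1ccc2ccc(=O)oc2c1
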